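**Strategy.** The route rests on cutting the tetrahydrofuran of the target (ring O, C7, C8, C9, C10) at O–C7 and C7–C8. The key step exploits this ring's substitution pattern: quaternary C7 sits between the ether oxygen and the oxygenated C8, and the same oxygen is bound to quaternary C10. In one operation a rhodium vinylcarbene from a vinyl diazoacetate (C6, C7, C11–C13) is captured by the tertiary hydroxyl of a β-hydroxy aldehyde (C8, C9, C10, C1), and the enol so formed closes onto the aldehyde. This makes the ring, both bonds and the C7 and C8 stereocentres. The ten-membered carbocycle is closed later by ring-closing metathesis at C4=C5.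

Key step: step 7

**Remarks.**
- Atom numbers are those of the germacrane skeleton of the target (C1–C15).
- Assumption: the aldol of step 7 follows its hydrogen-bonded course and therefore gives the C8 epimer of the carbinol that the target needs; steps 8 and 9 invert it.
- Lactol and hemiketal carbons and the new carbinol of triol 5 form as epimer mixtures and are drawn without configuration.

Step 1
Reactants: 1 (S)-2-methylglycidol
Product: 2 (R)-2-[(4-methoxybenzyloxy)methyl]-2-methyloxirane
Conditions: NaH, 4-methoxybenzyl chloride, Bu4NI (cat.), THF/DMF, 0 °C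
Reagents that add atoms: 4-methoxybenzyl chloride, COc1ccc(CCl)cc1
Why: Williamson ether synthesis on the primary alkoxide leaves the quaternary epoxide carbon (future C10) untouched, so its configuration is carried over (only the descriptor changes, through the new priorities).

Step 2
Reactants: 2 (R)-2-[(4-methoxybenzyloxy)methyl]-2-methyloxirane; 3 vinylmagnesium bromide
Product: 4 (R)-1-(4-methoxybenzyloxy)-2-methylpent-4-en-2-ol
Conditions: copper iodide CuI (10 mol %), THF, −30 → 0 °C
Reagents that add atoms: none
Why: Copper-catalysed Grignard opening of the 2,2-disubstituted epoxide is an SN2 attack at the unhindered CH2 terminus (future C9) and gives the tertiary C10 alcohol without touching the stereocentre.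

Step 3
Reactants: 4 (R)-1-(4-methoxybenzyloxy)-2-methylpent-4-en-2-ol
Product: 6 (R)-3-hydroxy-4-(4-methoxybenzyloxy)-3-methylbutanal, via triol 5 (not isolated)
Conditions: OsO4 (2 mol %), NaIO4, 2,6-lutidine, 1,4-dioxane/H2O, rt
Reagents that add atoms: osmium tetroxide, O=[Os](=O)(=O)=O; sodium periodate, [Na+].[O-][I](=O)(=O)=O
Why: Lemieux–Johnson cleavage (dihydroxylation, then periodate scission) turns the terminal alkene into the C8 aldehyde under buffered conditions that spare the PMB ether and should not dehydrate the β-hydroxy aldehyde, which is used without storage.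

Step 4
Reactants: 7 monomethyl itaconate (4-methyl ester)
Product: 9 methyl 3-(hydroxymethyl)but-3-enoate, via mixed anhydride 8 (not isolated)
Conditions: ClCO2Et, N-methylmorpholine, THF, −15 °C; then NaBH4, H2O, −15 → 0 °C
Reagents that add atoms: none
Why: Activation of the free acid as a mixed carbonic anhydride lets borohydride reduce only that carbonyl (1,2-reduction to the allylic alcohol, future C12) while the methyl ester (future C6) is left alone.

Step 5
Reactants: 9 methyl 3-(hydroxymethyl)but-3-enoate
Product: 10 methyl 3-[(tert-butyldimethylsilyloxy)methyl]but-3-enoate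
Conditions: TBSCl, imidazole, CH2Cl2, 0 °C → rt
Reagents that add atoms: tert-butyldimethylsilyl chloride, CC(C)(C)[Si](C)(C)Cl
Why: Standard silylation of the primary allylic alcohol, done at once so that the γ-hydroxy ester cannot lactonise.

Step 6
Reactants: 10 methyl 3-[(tert-butyldimethylsilyloxy)methyl]but-3-enoate
Product: 11 methyl 2-diazo-3-[(tert-butyldimethylsilyloxy)methyl]but-3-enoate
Conditions: 4-acetamidobenzenesulfonyl azide, DBU, MeCN, 0 °C
Reagents that add atoms: 4-acetamidobenzenesulfonyl azide, CC(=O)Nc1ccc(cc1)S(=O)(=O)N=[N+]=[N-]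
Why: Regitz diazo transfer to the α-carbon of a β,γ-unsaturated ester through its dienolate is the usual entry to vinyl diazoacetates; 11 is kept cold and used the same day because such compounds slowly electrocyclise to pyrazoles.

Step 7
Reactants: 6 (R)-3-hydroxy-4-(4-methoxybenzyloxy)-3-methylbutanal; 11 methyl 2-diazo-3-[(tert-butyldimethylsilyloxy)methyl]but-3-enoate
Product: 13 methyl (2S,3R,5R)-2-[3-(tert-butyldimethylsilyloxy)prop-1-en-2-yl]-3-hydroxy-5-[(4-methoxybenzyloxy)methyl]-5-methyltetrahydrofuran-2-carboxylate (3-OH cis to the ester and to CH2OPMB), via ester enol 12 (not isolated)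
Conditions: Rh2(OAc)4 (1 mol %), CH2Cl2, rt, 11 added over 3 h
Reagents that add atoms: none
Why: Rh2(OAc)4, a dimer of divalent rhodium, decomposes 11 to a rhodium-bound vinylcarbene at C7; the tertiary C10 hydroxyl of 6 attacks it (O–C7) and the oxonium ylide gives, by proton shift to the ester oxygen, enol 12, which adds to the C8 aldehyde (C7–C8) faster than it ketonises. The closest known reaction type is the rhodium- or copper-carbene O–H insertion of β-hydroxy ketones and aldehydes that an intramolecular aldol diverts into 3-hydroxytetrahydrofuran-2-carboxylates. The tetrahydrofuran (O, C7, C8, C9, C10) closes in a 5-(enolexo)-exo-trig aldol. C8 is set relative to C7 by the hydrogen bond from the enol OH to the aldehyde oxygen in a cis-fused bicyclic transition state, which puts the new hydroxyl syn to the ester (8R, corrected in steps 8 and 9); C7 is set relative to the existing C10 centre, whose methyl group should take the side of the bulky silyloxymethyl-vinyl arm and whose CH2OPMB arm the side of the hydrogen-bonded pair, so that C6 ends syn to C1 (7S). The step needs attack at the carbene carbon and not at the vinylogous terminus C13, and capture by O–H and not by the aldehyde oxygen: the carboxylate-ligated catalyst in a non-polar chlorinated solvent, slow addition of 11 and the greater nucleophilicity of the hydroxyl should secure this.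

Step 8
Reactants: 13 the 2,3-cis hydroxy ester from step 7
Product: 14 methyl (2S,5R)-2-[3-(tert-butyldimethylsilyloxy)prop-1-en-2-yl]-5-[(4-methoxybenzyloxy)methyl]-5-methyl-3-oxotetrahydrofuran-2-carboxylate
Conditions: Dess–Martin periodinane, NaHCO3, CH2Cl2, 0 °C → rt
Reagents that add atoms: none
Why: Dess–Martin oxidation removes the mis-set C8 stereocentre; quaternary C7 cannot epimerise and the PMB ether, silyl ether and alkene are inert.

Step 9
Reactants: 14 the C8 ketone
Product: 15 methyl (2S,3S,5R)-2-[3-(tert-butyldimethylsilyloxy)prop-1-en-2-yl]-3-hydroxy-5-[(4-methoxybenzyloxy)methyl]-5-methyltetrahydrofuran-2-carboxylate (3-OH trans to the ester)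
Conditions: Zn(BH4)2, Et2O, −20 °C
Reagents that add atoms: none
Why: Chelation-controlled hydride reduction of the β-keto ester: zinc bridges the ketone and ester carbonyls, which turns the ester toward the ketone plane and leaves the bulky 2-propenyl arm to shield the other face, so hydride should enter syn to the ester and the C8 hydroxyl end anti to it (8S), the ester itself not being reduced.

Step 10
Reactants: 15 the 2,3-trans hydroxy ester
Product: 16 the C8 tert-butyldimethylsilyl ether of 15
Conditions: TBSOTf, 2,6-lutidine, CH2Cl2, −78 → 0 °C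
Reagents that add atoms: tert-butyldimethylsilyl triflate, CC(C)(C)[Si](C)(C)OS(=O)(=O)C(F)(F)F
Why: Silyl triflate silylation of the hindered secondary alcohol blocks C8–OH against retro-aldol cleavage in the basic steps that follow and keeps it out of the later lactonisations.

Step 11
Reactants: 16 the bis-silyl PMB ester
Product: 17 the C6 aldehyde (CO2Me of 16 replaced by CHO)
Conditions: i-Bu2AlH (1.1 equiv), CH2Cl2, −78 °C; MeOH, then aq. potassium sodium tartrate
Reagents that add atoms: none
Why: Partial reduction of an α-alkoxy ester: the aluminium hemiacetal, chelated to the ring oxygen and flanked by quaternary C7, should survive at −78 °C and release the non-enolisable aldehyde only on work-up.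

Step 12
Reactants: 17 the C6 aldehyde; 3 vinylmagnesium bromide
Product: 18 the (6R) vinyl carbinol (C5 and its CH2 terminus added to C6)
Conditions: MgBr2·OEt2, CH2Cl2, −78 °C; then 3 (THF solution), −78 °C
Reagents that add atoms: none
Why: Cram-chelate controlled Grignard addition: magnesium ties the aldehyde oxygen to the ring ether oxygen, and the vinyl group then enters the carbonyl face next to the ring C8–H and not the face covered by the 2-propenyl arm, which should set C6 as R.

Step 13
Reactants: 18 the (6R) vinyl carbinol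
Product: 19 the C1,C6 diol (PMB removed)
Conditions: DDQ, CH2Cl2/aq. NaH2PO4–Na2HPO4 (pH 7), 0 °C
Reagents that add atoms: none
Why: Oxidative PMB cleavage by DDQ (benzylic oxocarbenium ion, then hydrolysis) frees the primary C1 hydroxyl; silyl ethers, isolated alkenes and the unactivated allylic alcohol are not oxidised.

Step 14
Reactants: 19 the C1,C6 diol
Product: 21 the bridged δ-lactone C6–O–C1(=O) (a 3,8-dioxabicyclo[3.2.1]octan-2-one), via lactol 20 (not isolated)
Conditions: TEMPO (20 mol %), PhI(OAc)2, CH2Cl2, rt
Reagents that add atoms: none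
Why: Nitroxyl-catalysed oxidative lactonisation of a 1,5-diol: the primary C1 alcohol goes to the aldehyde, the cis-disposed C6 hydroxyl captures it as a six-membered bridged lactol and this is oxidised on, so C1 reaches the carboxyl level while C6–OH is masked without a protecting group.

Step 15
Reactants: 21 the bridged δ-lactone; 22 4-bromo-2-methylbut-1-ene
Product: 25 the hydroxy ketone diene (free C6 carbinol; C1 ketone carrying the 3-methylbut-3-enyl chain C2–C4/C15), via Grignard reagent 23 (not isolated), via hemiketal 24 (not isolated)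
Conditions: Mg, THF, rt (22 → 23); then 21, THF, −78 → −40 °C; aq. NH4Cl
Reagents that add atoms: none
Why: Single Grignard addition to a lactone: the magnesium hemiketal, held in the bicycle and chelated by the α-ether oxygen, should not collapse in the cold (as with aldonolactones), and after work-up hemiketal 24 opens to the hindered C1 ketone and the free C6 alcohol (the two forms may equilibrate, which is harmless).

Step 16
Reactants: 25 the hydroxy ketone diene
Product: 26 the bicyclic (4Z)-alkene: 7,10-epoxygermacra-4,11(13)-dien-1-one with 6-OH and 8,12-bis(silyloxy) groups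
Conditions: second-generation Hoveyda–Grubbs catalyst (10 mol %), 1,4-benzoquinone (20 mol %), toluene (1 mM), 80 °C
Reagents that add atoms: none
Why: Ring-closing metathesis between the C5 vinyl and C4 isopropenyl groups, both held on one face of the tetrahydrofuran, closes the ten-membered carbocycle (nine-membered through the ether oxygen), in which only the Z-alkene is free of strain; the hindered C11=C13 alkene should take no part.

Step 17
Reactants: 26 the bicyclic (4Z)-alkene
Product: 27 the (4R,5S)-4,5-epoxide of 26
Conditions: VO(acac)2 (5 mol %), t-BuOOH (in decane), CH2Cl2, 0 °C → rt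
Reagents that add atoms: tert-butyl hydroperoxide, CC(C)(C)OO
Why: Hydroxyl-directed vanadium-catalysed epoxidation: the C6 alkoxide binds the vanadium peroxide and delivers oxygen to the C4=C5 face on its own side of the ring, the outcome known for (Z)-cycloalkenols of eight to ten ring atoms, which should give the cis-hydroxy epoxide; the C11=C13 alkene has no free hydroxyl and the ketone is inert.

Step 18
Reactants: 27 the epoxy alcohol
Product: 28 the C6,C12 diol (primary silyl ether removed)
Conditions: HF·pyridine, pyridine, THF, 0 °C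
Reagents that add atoms: none
Why: Fluoride-mediated desilylation is much faster for the primary allylic silyl ether at C12 than for the neopentyl-type secondary one at C8, and the pyridine buffer protects the epoxy alcohol.

Step 19
Reactants: 28 the C6,C12 diol
Product: 30 the α-methylene-γ-lactone (6,12-olide) with C1 ketone, 4,5-epoxide and C8 silyl ether, via lactol 29 (not isolated)
Conditions: TEMPO (20 mol %), PhI(OAc)2, CH2Cl2, rt
Reagents that add atoms: none
Why: Oxidative lactonisation of a 2-methylene-1,4-diol: the primary allylic C12 alcohol is oxidised to the enal, C6–OH closes the five-membered lactol and this is oxidised to the lactone; because C8–O is silylated only the 6,12-lactone can form.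

Step 20
Reactants: 30 the silylated keto lactone
Product: 31 the C8 alcohol
Conditions: HF·pyridine, THF, 0 °C → rt
Reagents that add atoms: none
Why: Acidic fluoride cleaves the last silyl ether without the basic conditions that would add to the methylene lactone; trisubstituted epoxides of this kind tolerate buffered HF.

Step 21
Reactants: 31 the C8 alcohol
Product: 32 CNP0241021.1
Conditions: methacrylic anhydride, Et3N, DMAP (cat.), CH2Cl2, 0 °C → rt
Reagents that add atoms: methacrylic anhydride, C=C(C)C(=O)OC(=O)C(C)=C
Why: DMAP-catalysed acyl transfer to the only free hydroxyl installs the C8 methacrylate with retention of configuration.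

**Compound list**

1 | (S)-2-methylglycidol | C1[C@@](CO)(C)O1 | starting material
2 | (R)-2-[(4-methoxybenzyloxy)methyl]-2-methyloxirane | C1[C@@](COCc2ccc(OC)cc2)(C)O1 | intermediate
3 | vinylmagnesium bromide | C=C[Mg]Br | starting material
4 | (R)-1-(4-methoxybenzyloxy)-2-methylpent-4-en-2-ol | C=CC[C@@](COCc1ccc(OC)cc1)(C)O | intermediate
5 | (4R)-5-(4-methoxybenzyloxy)-4-methylpentane-1,2,4-triol (C2 epimers) | OCC(O)C[C@@](COCc1ccc(OC)cc1)(C)O | intermediate
6 | (R)-3-hydroxy-4-(4-methoxybenzyloxy)-3-methylbutanal | O=CC[C@@](COCc1ccc(OC)cc1)(C)O | intermediate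
7 | monomethyl itaconate (4-methyl ester) | C=C(CC(=O)OC)C(=O)O | starting material
8 | ethyl carbonic mixed anhydride of 7 | C=C(CC(=O)OC)C(=O)OC(=O)OCC | intermediate
9 | methyl 3-(hydroxymethyl)but-3-enoate | C=C(CO)CC(=O)OC | intermediate
10 | methyl 3-[(tert-butyldimethylsilyloxy)methyl]but-3-enoate | C=C(CO[Si](C)(C)C(C)(C)C)CC(=O)OC | intermediate
11 | methyl 2-diazo-3-[(tert-butyldimethylsilyloxy)methyl]but-3-enoate | COC(=O)C(=[N+]=[N-])C(=C)CO[Si](C)(C)C(C)(C)C | intermediate
12 | ester enol of the O–H insertion product (C10–O–C7 ether, free C8 aldehyde) | COC(O)=C(O[C@@](C)(COCc1ccc(OC)cc1)CC=O)C(=C)CO[Si](C)(C)C(C)(C)C | intermediate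
13 | methyl (2S,3R,5R)-2-[3-(tert-butyldimethylsilyloxy)prop-1-en-2-yl]-3-hydroxy-5-[(4-methoxybenzyloxy)methyl]-5-methyltetrahydrofuran-2-carboxylate | O[C@@H]1C[C@@](COCc2ccc(OC)cc2)(C)O[C@@]1(C(=O)OC)C(=C)CO[Si](C)(C)C(C)(C)C | intermediate
14 | methyl (2S,5R)-2-[3-(tert-butyldimethylsilyloxy)prop-1-en-2-yl]-5-[(4-methoxybenzyloxy)methyl]-5-methyl-3-oxotetrahydrofuran-2-carboxylate | O=C1C[C@@](COCc2ccc(OC)cc2)(C)O[C@@]1(C(=O)OC)C(=C)CO[Si](C)(C)C(C)(C)C | intermediate
15 | methyl (2S,3S,5R)-2-[3-(tert-butyldimethylsilyloxy)prop-1-en-2-yl]-3-hydroxy-5-[(4-methoxybenzyloxy)methyl]-5-methyltetrahydrofuran-2-carboxylate | O[C@H]1C[C@@](COCc2ccc(OC)cc2)(C)O[C@@]1(C(=O)OC)C(=C)CO[Si](C)(C)C(C)(C)C | intermediate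
16 | C8 tert-butyldimethylsilyl ether of 15 | CC(C)(C)[Si](C)(C)O[C@H]1C[C@@](COCc2ccc(OC)cc2)(C)O[C@@]1(C(=O)OC)C(=C)CO[Si](C)(C)C(C)(C)C | intermediate
17 | C6 aldehyde from 16 | CC(C)(C)[Si](C)(C)O[C@H]1C[C@@](COCc2ccc(OC)cc2)(C)O[C@@]1(C=O)C(=C)CO[Si](C)(C)C(C)(C)C | intermediate
18 | (6R) vinyl carbinol from 17 | CC(C)(C)[Si](C)(C)O[C@H]1C[C@@](COCc2ccc(OC)cc2)(C)O[C@@]1([C@H](O)C=C)C(=C)CO[Si](C)(C)C(C)(C)C | intermediate
19 | C1,C6 diol (18 without PMB) | CC(C)(C)[Si](C)(C)O[C@H]1C[C@@](CO)(C)O[C@@]1([C@H](O)C=C)C(=C)CO[Si](C)(C)C(C)(C)C | intermediate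
20 | bridged lactol C6–O–C1H(OH) (C1 epimers) | CC(C)(C)[Si](C)(C)O[C@H]1C[C@@]2(C)O[C@@]1([C@@H](C=C)OC2O)C(=C)CO[Si](C)(C)C(C)(C)C | intermediate
21 | bridged δ-lactone C6–O–C1(=O), a 3,8-dioxabicyclo[3.2.1]octan-2-one | CC(C)(C)[Si](C)(C)O[C@H]1C[C@@]2(C)O[C@@]1([C@@H](C=C)OC2=O)C(=C)CO[Si](C)(C)C(C)(C)C | intermediate
22 | 4-bromo-2-methylbut-1-ene | C=C(C)CCBr | starting material
23 | 3-methylbut-3-enylmagnesium bromide | C=C(C)CC[Mg]Br | intermediate
24 | bridged hemiketal C6–O–C1(OH)(3-methylbut-3-enyl) (C1 epimers) | CC(C)(C)[Si](C)(C)O[C@H]1C[C@@]2(C)O[C@@]1([C@@H](C=C)OC2(O)CCC(C)=C)C(=C)CO[Si](C)(C)C(C)(C)C | intermediate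
25 | hydroxy ketone diene (free (6R) carbinol; C1 ketone with 3-methylbut-3-enyl chain) | CC(C)(C)[Si](C)(C)O[C@H]1C[C@@](C(=O)CCC(C)=C)(C)O[C@@]1([C@H](O)C=C)C(=C)CO[Si](C)(C)C(C)(C)C | intermediate
26 | bicyclic (4Z)-alkene: 6-hydroxy-8,12-bis(tert-butyldimethylsilyloxy)-7,10-epoxygermacra-4,11(13)-dien-1-one | CC(C)(C)[Si](C)(C)O[C@H]1C[C@@]2(C)O[C@@]1([C@H](O)/C=C(C)\CCC2=O)C(=C)CO[Si](C)(C)C(C)(C)C | intermediate
27 | (4R,5S)-4,5-epoxide of 26 | CC(C)(C)[Si](C)(C)O[C@H]1C[C@@]2(C)O[C@@]1([C@H](O)[C@@H]3O[C@]3(C)CCC2=O)C(=C)CO[Si](C)(C)C(C)(C)C | intermediate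
28 | C6,C12 diol (27 without the primary silyl group) | CC(C)(C)[Si](C)(C)O[C@H]1C[C@@]2(C)O[C@@]1([C@H](O)[C@@H]3O[C@]3(C)CCC2=O)C(=C)CO | intermediate
29 | five-membered lactol C6–O–C12H(OH) (C12 epimers) | CC(C)(C)[Si](C)(C)O[C@H]1C[C@@]2(C)O[C@@]13C(=C)C(O)O[C@@H]3[C@@H]1O[C@]1(C)CCC2=O | intermediate
30 | C8 tert-butyldimethylsilyl ether of the des-methacryloyl target | CC(C)(C)[Si](C)(C)O[C@H]1C[C@@]2(C)O[C@@]13C(=C)C(=O)O[C@@H]3[C@@H]1O[C@]1(C)CCC2=O | intermediate
31 | des-methacryloyl target (free C8 alcohol) | O[C@H]1C[C@@]2(C)O[C@@]13C(=C)C(=O)O[C@@H]3[C@@H]1O[C@]1(C)CCC2=O | intermediate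
32 | CNP0241021.1 | C=C(C)C(=O)O[C@H]1C[C@@]2(C)O[C@@]13C(=C)C(=O)O[C@@H]3[C@@H]1O[C@]1(C)CCC2=O | target

**Totals.** Total step count: 21. Longest linear sequence: 18 steps (steps 1–3 and 7–21; the diazo ester branch, steps 4–6 and 7–21, is equally long).

**Steps most likely to fail**

1. Step 7 (key step). What may go wrong: the alcohol attacks the vinylogous terminus C13 of the vinylcarbene, the diazo ester electrocyclises to a pyrazole before it meets the catalyst, or the C10 centre discriminates poorly between the two faces at C7. Fallback, setting out from 6 and coming back at 16: the vinyl group is replaced by a ketone, so that a carbene with no vinylogous site is used, and C13 is added afterwards. The imidazolide of commercial (tert-butyldimethylsilyloxy)acetic acid is C-acylated with potassium methyl malonate (MgCl2, Et3N) to give methyl 4-(tert-butyldimethylsilyloxy)-3-oxobutanoate F1. Diazo transfer (4-acetamidobenzenesulfonyl azide, Et3N) gives methyl 2-diazo-4-(tert-butyldimethylsilyloxy)-3-oxobutanoate F2. With 6 and Rh2(OAc)4 this should give, by the same O–H insertion and aldol closure (a trace of Et3N if the β-dicarbonyl enol lingers), the 2-acyl-3-hydroxytetrahydrofuran F3. Here the enolised ketone is the hydrogen-bond donor, so the C8 hydroxyl should come out anti to the ester. Silylation (TBSOTf, 2,6-lutidine) gives the silyl ether F4, and Takai–Lombardo methylenation of the ketone (Zn, CH2Br2, TiCl4) gives 16; steps 8–10 then fall away.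

2. Step 16 (ring-closing metathesis). What may go wrong: intermolecular metathesis outruns closure of the medium ring at the hindered 1,1-disubstituted alkene, or ruthenium hydrides isomerise the allylic alcohol. Fallback, setting out from 25 and coming back at 26: the C6 hydroxyl and the C1 ketone are locked as the bridged methyl ketal F5 (MeOH, HC(OMe)3, pyridinium p-toluenesulfonate). In F5 both alkenes hang from one six-membered ring and metathesis has only to close a seven-membered oxepene, which should give the tricyclic ketal F6. Mild aqueous acid (AcOH/THF/H2O) then opens the ketal to 26.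

3. Step 17 (directed epoxidation). What may go wrong: oxygen is delivered to the wrong alkene face if the ring holds the C6 hydroxyl away from the alkene or if the C6–O–C1 hemiketal form binds vanadium through its other hydroxyl, or the epoxy alcohol opens. Fallback, setting out from 26 and coming back at 30: the lactone is built first and the epoxide made by the halohydrin route, which places oxygen on the face opposite to the one an electrophile attacks. HF·pyridine/pyridine removes the primary silyl ether of 26 to give the diol F7. TEMPO/PhI(OAc)2 gives the methylene lactone F8. N-Bromosuccinimide in wet 1,2-dimethoxyethane should give the bromohydrin F9 (Br at C5 on the outer face, OH at the tertiary C4 from the inner face). K2CO3 in acetone closes the epoxide with inversion at C5 to give 30.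

**Further compounds**

F1 | step 7 | methyl 4-(tert-butyldimethylsilyloxy)-3-oxobutanoate | COC(=O)CC(=O)CO[Si](C)(C)C(C)(C)C
F2 | step 7 | methyl 2-diazo-4-(tert-butyldimethylsilyloxy)-3-oxobutanoate | COC(=O)C(=[N+]=[N-])C(=O)CO[Si](C)(C)C(C)(C)C
F3 | step 7 | methyl 2-[(tert-butyldimethylsilyloxy)acetyl]-3-hydroxy-5-[(4-methoxybenzyloxy)methyl]-5-methyltetrahydrofuran-2-carboxylate (3-OH anti to the ester) | O[C@H]1C[C@@](COCc2ccc(OC)cc2)(C)O[C@@]1(C(=O)OC)C(=O)CO[Si](C)(C)C(C)(C)C
F4 | step 7 | C8 tert-butyldimethylsilyl ether of F3 | CC(C)(C)[Si](C)(C)O[C@H]1C[C@@](COCc2ccc(OC)cc2)(C)O[C@@]1(C(=O)OC)C(=O)CO[Si](C)(C)C(C)(C)C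
F5 | step 16 | bridged methyl ketal of 25 (C6–O–C1(OMe)) | CC(C)(C)[Si](C)(C)O[C@H]1C[C@@]2(C)O[C@@]1([C@@H](C=C)OC2(OC)CCC(C)=C)C(=C)CO[Si](C)(C)C(C)(C)C
F6 | step 16 | tricyclic ketal with the (4Z)-alkene in a seven-membered oxepene | CC(C)(C)[Si](C)(C)O[C@H]1C[C@@]2(C)O[C@@]1([C@H]3/C=C(C)\CCC2(OC)O3)C(=C)CO[Si](C)(C)C(C)(C)C
F7 | step 17 | C6,C12 diol of the (4Z)-alkene (26 without the primary silyl group) | CC(C)(C)[Si](C)(C)O[C@H]1C[C@@]2(C)O[C@@]1([C@H](O)/C=C(C)\CCC2=O)C(=C)CO
F8 | step 17 | (4Z)-alkene α-methylene-γ-lactone with C1 ketone and C8 silyl ether | CC(C)(C)[Si](C)(C)O[C@H]1C[C@@]2(C)O[C@@]13C(=C)C(=O)O[C@@H]3/C=C(C)\CCC2=O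
F9 | step 17 | bromohydrin of F8 (5-bromo, 4-hydroxy, anti) | CC(C)(C)[Si](C)(C)O[C@H]1C[C@@]2(C)O[C@@]13C(=C)C(=O)O[C@@H]3[C@@H](Br)[C@@](O)(C)CCC2=O
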